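All constants come from no measurement; no experiment stands behind them.

Which flask sends the most tris adduct to tetra adduct rather than to side product?

common to all: time 3.0 h

| run | substrate | reagent | remark |
|---|---|---|---|
| red | 0.050 M | 0.0750 M | everything together at the start |
| green | 0.050 M (fed, over 80 min) | 0.0750 M | all else is in the flask from the start; the feed brings no volume worth counting |
| violet | 0.050 M | 0.0750 M (fed, over 80 min) | all else is in the flask from the start; the feed brings no volume worth counting |

- the flask with the highest share of tetra adduct in tetra adduct plus side product ("all alike" if they lie within 1.5 percentage points) (red / green / violet / all alike)
- share of tetra adduct in tetra adduct plus side product at the end, red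
- share of tetra adduct in tetra adduct plus side product at the end, green
- share of tetra adduct in tetra adduct plus side product at the end, violet

    tris adduct → side product (k1 = 7.6 × 10⁻⁴ s⁻¹)
    reagent + bis adduct → tris adduct (k2 = 0.014 M⁻¹ s⁻¹)
    reagent + tris adduct → tetra adduct (k3 = 0.074 M⁻¹ s⁻¹)
    substrate + reagent → single product (k4 = 0.034 M⁻¹ s⁻¹)
    reagent + single product → bis adduct (k5 = 0.0037 M⁻¹ s⁻¹)

Tris adduct stands at a branch point. Dividing the rate of tetra adduct making by that of side product making cancels tris adduct and time, which leaves the reagent fraction over a fixed level. That level is the rate constant of the loss over that of the capture, per reagent charge: 13.7% of the charge. This is the fork level, the reagent fraction at which both branches run equally, and the reagent fraction divided by it is the selectivity factor.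

So what reagent fraction meets the single product? In red, substrate has a half-life of 0.076 h and single product 0.69 h, so substrate goes faster and single product waits for it. Reagent then stands near 33.3% of its charge, 2.43 times the fork level, and the tetra adduct share of the flow is 70.9%.

In green, the first substrate meets reagent near its whole charge, so that share is 88.0% at the start.

In violet, reagent is consumed as it is fed. Its early fraction is the feed rate over the capture by substrate as charged, 12.3%, which is below the fork level, and that gives 47.2%. This fraction climbs as substrate falls.

Red starts at that same share, but red's reagent falls towards 33.3% of its charge with a substrate half-life of 0.076 h, while green's fall is spread over the feed of 80 min. Green's single product therefore meets more reagent than red's, and green's start stands above violet's, so the reckoning names green. It leaves red and violet unranked.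

The forecast named green, with 45% for red, 63% for green and 51% for violet, holding that “what matters is how much reagent remains while tris forms”.

The simulation gives green, with 48.7% for red, 63.0% for green and 51.4% for violet.

In green, half of the tris adduct making up to the end was done by 1.07 h, while capture outran loss 4.2 to one at 0.784 h and reagent still stood at 23.0% of its charge, 1.68 times the fork level, at 1.33 h. By 3.00 h, green's reagent had fallen to 2.03%, 0.148 of the fork level, with 0.415% of tris adduct still standing. A neighbour of green charged with 0.020 M of substrate ended with reagent at 31.0%, 2.26 times the fork level, and a share of 78.5%.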